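## Retrosynthetic overview

- The dihydropyran ring (C4–O and C5–C7' bonds) is disconnected by an inverse-electron-demand oxa-Diels–Alder reaction into an acylmethylene trione heterodiene and (−)-β-caryophyllene. This cycloaddition, run under a chiral copper–bis(oxazoline) catalyst, is the proposed new step and sets C4, C5 and C7'.
- The heterodiene comes from a Knoevenagel condensation of syncarpic acid with 3-methyl-2-oxobutanal.
- Syncarpic acid comes from dearomatising tetramethylation of phloroacetophenone followed by deacetylation; the glyoxal comes from Riley oxidation of 3-methylbutan-2-one.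
- Ring order: the cyclobutane and the nine-membered ring (with C1 and C9) arrive intact in caryophyllene, the trione ring is made first (steps 1–2), and the dihydropyran ring is formed last (step 5).

Assumption: (−)-β-caryophyllene is accepted as a commercial chiral-pool starting material; caryophyllane numbering is used (C4=C5 is the endocyclic alkene, C8=C15 the exocyclic methylene) and C7' is the methine that carries the isobutyryl group, so the target is (1R,4R,5S,9S,7'R).

Abbreviation: tBu-box is 2,2'-(propane-2,2-diyl)bis(4-tert-butyl-4,5-dihydro-1,3-oxazole).

## Route

Step 1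
Reactants: 1 2',4',6'-trihydroxyacetophenone
Product: 2 4-acetyl-5-hydroxy-2,2,6,6-tetramethylcyclohex-4-ene-1,3-dione (acetylsyncarpic acid)
Conditions: MeI (6 equiv), NaOMe (5 equiv), MeOH, reflux; then aq HCl work-up
Reagents that add atoms: iodomethane, CI
Why: Exhaustive C-methylation of the phloroglucinol polyanion (dearomatising alkylation) is favoured over O-methylation in methanol and stops once both free ring carbons are quaternary while the acetyl-bearing carbon stays enolised, so the tetramethyl trione forms without any stereocentre.

Step 2
Reactants: 2 4-acetyl-5-hydroxy-2,2,6,6-tetramethylcyclohex-4-ene-1,3-dione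
Product: 3 5-hydroxy-2,2,6,6-tetramethylcyclohex-4-ene-1,3-dione (syncarpic acid)
Conditions: 6 M HCl (aq), reflux
Reagents that add atoms: none
Why: Acid-mediated retro-Claisen deacylation, in which water adds to the exocyclic acetyl carbonyl of the 2-acyl-1,3-dione and C–C cleavage releases acetic acid and the stabilised trione enol, with the gem-dimethyl positions inert and no stereocentre involved.

Step 3
Reactants: 4 3-methylbutan-2-one
Product: 5 3-methyl-2-oxobutanal
Conditions: SeO2 (1.0 equiv), 1,4-dioxane/H2O, reflux; distillation
Reagents that add atoms: selenium dioxide, O=[Se]=O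
Why: Riley oxidation, in which SeO2 oxidises the methyl group of the methyl ketone through its enol (ene reaction then [2,3]-sigmatropic shift) to the aldehyde while the tertiary α-carbon cannot be taken to a carbonyl, and no stereocentre is formed.

Step 4
Reactants: 3 syncarpic acid; 5 3-methyl-2-oxobutanal
Product: 7 2-(3-methyl-2-oxobutylidene)-4,4,6,6-tetramethylcyclohexane-1,3,5-trione, via aldol adduct 6 (not isolated)
Conditions: 5 (2 equiv), piperidinium acetate (5 mol%), 4 Å MS, CH2Cl2, 0 °C to rt, slow addition of 3; rapid filtration through silica
Reagents that add atoms: none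
Why: Knoevenagel condensation, in which the acidic trione enol adds to the highly electrophilic aldehyde carbon of the glyoxal (not its hindered ketone) and the aldol adduct dehydrates under amine-salt catalysis, with slow addition of 3 to excess 5 suppressing a second Michael addition; the trione is symmetric, so there is no alkene isomer and no stereocentre.

Step 5
Reactants: 7 2-(3-methyl-2-oxobutylidene)-4,4,6,6-tetramethylcyclohexane-1,3,5-trione; 8 (−)-β-caryophyllene
Product: 9 target
Conditions: 8 (1.5 equiv), [Cu(tBu-box)](SbF6)2 (10 mol%, from CuCl2, AgSbF6 and the ligand enantiomer giving the 7'R product), 4 Å MS, CH2Cl2, −60 to −40 °C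
Reagents that add atoms: none
Why: Proposed new method: a bis(oxazoline)–divalent-copper-catalysed inverse-electron-demand oxa-Diels–Alder reaction of an acylmethylene-1,3-dione with an unactivated, strained trisubstituted (E)-cycloalkene, in which square-planar copper chelates the side-chain carbonyl and the ring carbonyl cis to it (a planar seven-membered Z-ene-1,4-dione chelate, O···O about 2.7 Å), lowering the LUMO while leaving the other ring carbonyl free to act as the diene oxygen and to close onto C4 before the developing tertiary cation can cyclise transannularly; in a qualitative model, with the chosen ligand enantiomer, the tert-butyl group beside the acyl oxygen blocks the Si face of C7' so the alkene adds to its Re face (7'R), caryophyllene reacts through its major αα/βα conformers on the face that also gives natural caryophyllene oxide (4R), the polarised asynchronous transition state places oxygen on the tertiary C4 and carbon on C5, and suprafacial addition to the E alkene gives the trans ring fusion (5S) with C6 and the C4 methyl endo, so H-5 and H-7' end up cis; the closest known reaction types are the uncatalysed thermal hetero-Diels–Alder reaction of syncarpic-acid-derived alkylidene triones with caryophyllene and the copper–bis(oxazoline)-catalysed hetero-Diels–Alder reaction of chelating β,γ-unsaturated α-keto esters with enol ethers.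

## Compound list

1 | 2',4',6'-trihydroxyacetophenone (phloroacetophenone) | CC(=O)c1c(O)cc(O)cc1O | starting material
2 | 4-acetyl-5-hydroxy-2,2,6,6-tetramethylcyclohex-4-ene-1,3-dione (acetylsyncarpic acid) | CC(=O)C1=C(O)C(C)(C)C(=O)C(C)(C)C1=O | intermediate
3 | 5-hydroxy-2,2,6,6-tetramethylcyclohex-4-ene-1,3-dione (syncarpic acid, enol form) | CC1(C)C(=O)C=C(O)C(C)(C)C1=O | intermediate
4 | 3-methylbutan-2-one | CC(C)C(C)=O | starting material
5 | 3-methyl-2-oxobutanal (isopropylglyoxal) | CC(C)C(=O)C=O | intermediate
6 | 5-hydroxy-4-(1-hydroxy-3-methyl-2-oxobutyl)-2,2,6,6-tetramethylcyclohex-4-ene-1,3-dione (racemic aldol adduct, not isolated) | CC(C)C(=O)C(O)C1=C(O)C(C)(C)C(=O)C(C)(C)C1=O | intermediate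
7 | 2-(3-methyl-2-oxobutylidene)-4,4,6,6-tetramethylcyclohexane-1,3,5-trione (heterodiene) | CC(C)C(=O)C=C1C(=O)C(C)(C)C(=O)C(C)(C)C1=O | intermediate
8 | (−)-β-caryophyllene, (1R,4E,9S) | C/C1=C\CCC(=C)[C@H]2CC(C)(C)[C@@H]2CC1 | starting material
9 | target, (1R,4R,5S,9S,7'R): dihydropyran formed by O–C4 and C7'–C5, trans-fused to the nine-membered ring, H-5 and H-7' cis, isobutyryl on C7', 8(15)-methylene intact | C=C1CC[C@H]2[C@@H](C(=O)C(C)C)C3=C(O[C@]2(C)CC[C@@H]2[C@@H]1CC2(C)C)C(C)(C)C(=O)C(C)(C)C3=O | target

## Step count and risk

Total step count: 5. Longest linear sequence: 4 steps (steps 1, 2, 4 and 5; step 3 is a one-step side branch).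

The three steps most likely to fail:

**Step 5 (the proposed new cycloaddition).** The ligand sits far from the reacting termini, so facial control may be weak; the expected induction rests on a qualitative model only. The product may also inhibit the catalyst by chelation, and the Lewis acid may trigger cationic transannular chemistry of caryophyllene. The fallback is known chemistry that relies on substrate control and recycling instead of catalyst control. It sets out from 3, 5 and 8: the heterodiene is generated in the flask and trapped thermally (piperidinium acetate cat., toluene, 80 °C), the established domino Knoevenagel/hetero-Diels–Alder entry to this family of meroterpenoids. The strained C4=C5 bond reacts mainly on its more accessible face and gives 9 together with, as principal co-product, the target's (7'S)-epimer F1. The two are separated by chromatography; F1 is then equilibrated with DBU in toluene through the enol of the isobutyryl ketone and the mixture is separated again. The fallback comes back to the route at 9.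

**Step 3 (Riley oxidation).** The yield may be modest, over-oxidation is possible, and the volatile glyoxal is hard to free from its hydrate and from selenium residues. The fallback sets out from 4. Bromination on the methyl group (Br2, MeOH, 0–10 °C) gives 1-bromo-3-methylbutan-2-one F2, and Kornblum oxidation (DMSO, NaHCO3, rt) converts the bromide to the aldehyde. It comes back to the route at 5.

**Step 4 (Knoevenagel condensation).** The very electrophilic heterodiene may capture a second molecule of 3, or hydrate or decompose on isolation. The fallback sets out from 3 and builds the alkene by selenoxide elimination under anhydrous, nucleophile-free conditions. C-alkylation of 3 with 1-bromo-3-methylbutan-2-one F2 (commercial, or made as above; K2CO3, CHCl3, rt) gives 5-hydroxy-2,2,6,6-tetramethyl-4-(3-methyl-2-oxobutyl)cyclohex-4-ene-1,3-dione F3. Selenenylation at the ring carbon (PhSeCl, pyridine, CH2Cl2, 0 °C) gives 4,4,6,6-tetramethyl-2-(3-methyl-2-oxobutyl)-2-(phenylselanyl)cyclohexane-1,3,5-trione F4. Oxidation with mCPBA in CH2Cl2 at −78 °C gives the corresponding selenoxide F5, which undergoes syn-elimination towards the only available β-hydrogens on warming to 0 °C. It comes back to the route at 7.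

## Further compounds

F1 | step 5 | (7'S)-epimer of the target, (1R,4R,5S,9S,7'S) | C=C1CC[C@H]2[C@H](C(=O)C(C)C)C3=C(O[C@]2(C)CC[C@@H]2[C@@H]1CC2(C)C)C(C)(C)C(=O)C(C)(C)C3=O
F2 | step 3 | 1-bromo-3-methylbutan-2-one | CC(C)C(=O)CBr
F3 | step 4 | 5-hydroxy-2,2,6,6-tetramethyl-4-(3-methyl-2-oxobutyl)cyclohex-4-ene-1,3-dione | CC(C)C(=O)CC1=C(O)C(C)(C)C(=O)C(C)(C)C1=O
F4 | step 4 | 4,4,6,6-tetramethyl-2-(3-methyl-2-oxobutyl)-2-(phenylselanyl)cyclohexane-1,3,5-trione | CC(C)C(=O)CC1([Se]c2ccccc2)C(=O)C(C)(C)C(=O)C(C)(C)C1=O
F5 | step 4 | 4,4,6,6-tetramethyl-2-(3-methyl-2-oxobutyl)-2-(phenylseleninyl)cyclohexane-1,3,5-trione (selenoxide, racemic at selenium, not isolated) | CC(C)C(=O)CC1([Se](=O)c2ccccc2)C(=O)C(C)(C)C(=O)C(C)(C)C1=O
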